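Remarks on the chemistry
- Numbering: ring atoms are numbered as in germacranes (ring C1–C10, lactone carbons C11–C13, C14 = methyl on C10, C15 = carbon on C4). α/β refer to the usual flat drawing of the ring, in which H-7 is α.
- Structures: the two partners and the product of the key step map correctly onto the target (8R in the enone, 3S in the cyclobutene, E at C1=C10, ring-cis at C4=C5), so no structural correction is needed. Three things are changed in the precursor design: the C8 oxygen carries TMS, not the silyl group used on C3; the cyclobutene is made in enantiopure form by a resolution (an achiral cyclobutanone route without one would give a racemate); and this thermally labile 3-oxycyclobutene is handled cold.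
- Assumption: both lipase resolutions follow the empirical size rule for secondary alcohols with the sp2-substituted flank as the large group, so the wanted enantiomer is the recovered alcohol in each case.

## Structural features

Compound 31 is a germacranolide of the heliangolide type: a ten-membered carbocycle (C1–C10) trans-fused across C6–C7 to an α-methylene-γ-butyrolactone (C11–C13, ring oxygen on C6). The carbocycle carries a ring-cis trisubstituted alkene C4=C5 (4Z) with the hydroxymethyl carbon C15 on C4, a free 3β-hydroxyl next to it, and a trans epoxide at C1–C10 (1R,10R) with the methyl C14 on C10. Three stereocentres stand in a row: C6 (α-O), C7 (α-H) and C8 (β-O, esterified with (S)-2-methylbutanoic acid). C3 is separated from them by the alkene, and the epoxide pair C1/C10 by the methylenes C2 and C9. The fragile groups are the α-methylene lactone (a Michael acceptor that tolerates neither nucleophiles nor strong base), the epoxide (acid opens it with transannular participation of C4=C5), the two allylic alcohols and the α-branched ester (epimerisable, able to migrate). The real difficulty is the medium ring itself, with two alkene-level units of opposite ring geometry and six ring stereocentres, because end-to-end closure of a ten-membered ring costs entropy and transannular strain. The key step uses the 1,5-relation of C1=C10 (the epoxide at its alkene level) and C4=C5 across the C2–C3 bond: the six atoms C10, C1, C2, C3, C4, C5 fold into a bicyclo[2.2.0]hexane, and the remaining chain C5–C6–C7–C8–C9–C10, oxygenated at C6 and C8, is a 5-oxygenated cyclohex-2-enone. C6 therefore arrives as a ketone, which opens C7 to enolate chemistry, and the C8 oxygen sits β to it, where it can steer that chemistry.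

## Logic of the disconnections

31 from 30. The two O–Si bonds at C3 and C15 are cut last. Free allylic alcohols would direct a peracid to C4=C5 and compete in the acylation, so they stay masked to the end. The gain is chemoselectivity in every earlier step. The demand is a fluoride source mild enough for the epoxide, the α-methylene lactone and the ester.

30 from 29. The two C–O bonds of the oxirane are cut. The trans epoxide maps onto the E-alkene that the key step delivers, and two stereocentres disappear. The forward step must pick C1=C10 over C4=C5 and C11=C13 and must attack the correct face.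

29 from 27 and 28. The acyl C–O bond at C8 is cut. The α-branched ester would not survive the enolate steps, so it enters after them, and its stereocentre is bought with 28. The demand is that C8–OH be the only free hydroxyl, which requires a silyl group on C8 orthogonal to those on C3 and C15 (27 from 26).

26 from 23. The C11=C13 bond is cut. The exocyclic methylene is the most electrophilic site of the molecule and is therefore made late, from the saturated lactone. This needs a lactone enolate at a stage where no other enolisable or base-labile group is present.

23 from 21 (through 22). The lactone C12–O bond and the C6–H bond are cut. The C6 oxygen is the carbonyl of the ring precursor, so the lactone ring and the C6 stereocentre vanish together. The demand is 1,2-hydride delivery to one face of the C6 ketone, cis to the C7 arm.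

21 from 19 (through 20). The C7–C11 bond is cut. C7 is the only enolisable α-carbon of the C6 ketone, and the free C8 hydroxyl of 19 can organise the enolate. Two carbons and the C7 stereocentre are removed. The forward step needs a dianion that neither undergoes retro-aldol cleavage nor is deprotonated elsewhere, delivery cis to the C8 oxygen, and capping of that oxygen before it lactonises.

19 from 18, 17 and 15 (through 16). No skeletal bond is cut; these are oxidation-level and protecting-group changes. The ester that the key step requires must become CH2O before any lactone exists, because no hydride distinguishes a conjugated ester from a γ-lactone. The ketone is reduced along with it and restored afterwards. The demands are silylation of the primary hydroxyl only and oxidation of the allylic secondary hydroxyl only.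

15 from 7 and 13 (through 14). In the retrosynthetic sense C5–C10 and C1–C4 are re-formed to give 14, and then C4–C5 and C1–C10 are cut. A ten-membered ring with two alkenes becomes two small rings with one stereocentre each, and no medium ring has to be cyclised. The demands are head-to-head regiochemistry, E geometry at C1=C10, ring-cis geometry at C4=C5, and survival of the product at the temperature of fragmentation.

13 from 12, 11, 8 and 9 (through 10). The O–Si bond is cut, then the enantiomers are separated, then the two ring bonds that join the propiolate carbons to the vinyl ether carbons (germacrane C3–C4 and C1–C2) are cut. The four-membered ring is reduced to two commercial two-carbon units. The demands are the correct orientation of the stepwise cycloaddition, a clean enantiomer separation, and cold handling.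

7 from 6, 5, 3, 2 and 1 (through 4). In turn the O–Si bond, the enantiomer pair, the C10–C14 bond (methyl addition with enone transposition), the enol ether C–O bond and the arene are taken back. The six-membered partner is reduced to an achiral, symmetric triphenol. The demand is that the β-hydroxy ketone never meets conditions that dehydrate it to a phenol.

## Other disconnections considered

Alternative 1: The cut is C1–C2, with the C3–O bond formed in the same event. The open-chain oxime A2 (aldoxime at C1 on the C10 carbinol carbon, diene terminus C2=C3–C4=C5, lactone already in place) would be oxidised (NaOCl) to its nitrile oxide function, which adds to the terminal vinyl group and gives the isoxazoline-bridged ten-membered lactone A1.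
- In its favour: the intramolecular dipolar cycloaddition runs near room temperature, tolerates the lactone and the ethers, has the intrinsic regiochemistry (carbon to the terminal CH2), and delivers the C3 oxygen and a masked C1 carbonyl at once. The C10 carbinol is fixed in the open chain, so the epoxide would be closed by displacement at C1 and not by face-selective epoxidation. On the C1/C10 problem it is the better plan.
- Against it here: the ten-membered ring is closed end to end, which requires high dilution and competes with dimerisation of the dipole. The C3 configuration rests on the facial selectivity of a flexible chain, whereas the chosen plan brings C3 in resolved. After ring closure the N–O bond must be cleaved without touching the alkenes (Mo(CO)6), and the C1 ketone must be reduced with control, sulfonylated and closed to the epoxide. Methylenation, deprotection and acylation still follow, and four stereocentres (C6, C7, C8, C10) must first be built in a linear chain.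
- Comparison: structurally it is better for the epoxide, worse for C3, and equal for the lactone and the C8 ester. Mechanistically it is milder than photolysis followed by heating to 190 °C. In step economy it is likely the longer route.

Alternative 2: The cut is the lactone C6–O bond. The ring acid A4 (C6 as a methylene, an acrylic acid on C7, epoxide and C8 ester already present) would be converted into its acyloxy radical, for example by PhI(OAc)2/I2 and light. A 1,5-hydrogen transfer from allylic C6, oxidation of the allyl radical (Cu(OAc)2, divalent copper) and capture by the carboxylate would give A3, the bis-silyl ether of 31.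
- In its favour: it forms the lactone on the fully decorated ring one step before the end, needs no C6 carbonyl and no reduction–lactonisation–methylenation sequence, and so has the better endgame step economy. The six-membered transition state, the weak allylic C6–H bond and the slow decarboxylation of an acryloyloxy radical all support it.
- Against it here: it closes no carbocycle, so A4 must still be made by another ring synthesis, and an enone-based one would have to remove the C6 oxygen it naturally provides. The oxygen radical has other outlets: hydrogen on C8 is also 1,5-related, and addition to C4=C5 or to the acrylate is possible. The allyl cation can be captured at C4, and the C6 configuration is set only by ring conformation, whereas the chosen plan uses a chiral reducing catalyst.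
- Comparison: better in late-stage economy, weaker in mechanistic control, and equal to the chosen plan in depending on the conformation of the medium ring for at least one stereocentre.

Alternative 3: The cut is C3–C4. The open-chain iodo aldehyde A6 ((Z)-alkenyl iodide at C4, aldehyde at C3, lactone, exocyclic methylene and C8 ester in place) would be closed with NiCl2/CrCl3 as catalysts, trivalent chromium being reduced to divalent chromium at the cathode, to give the allylic alcohol A5.
- In its favour: the alkenyl–chromium addition tolerates esters and lactones. The ring-cis geometry of C4=C5 is carried stereospecifically from the iodide, and the E geometry of C1=C10 comes from acyclic olefination. On alkene geometry it is therefore better than a thermal diyl cleavage. Only epoxidation and desilylation remain afterwards, and chromium stays catalytic.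
- Against it here: C3 is created during the macrocyclisation, so its configuration depends on substrate bias or on a chiral ligand, whereas the chosen plan brings it in resolved. The closure again needs high dilution and must overcome the strain of a ring that already contains an E-alkene. The free C3 hydroxyl of A5 would direct the later peracid to C4=C5 unless it is protected first. The acrylate is exposed to the cathode, and the C6/C7/C8 triad has to be assembled linearly.
- Comparison: better on alkene geometry and on carrying the final ester through, worse on C3 and on the entropic cost of ring closure, equal on the late epoxidation problem, and similar in total step count.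

Key step: step 9

## Steps

Step 1
Reactants: 1 phloroglucinol
Product: 2 5-hydroxycyclohexane-1,3-dione
Conditions: H2 (3 atm), Rh/Al2O3 (5 wt %), NaOH (1.0 equiv), H2O, 25 °C; then HCl to pH 3, 0 °C
Reagents that add atoms: none
Why: Partial hydrogenation of the mono-phenolate stops at the 1,3-dione because its enolate resists further reduction, the same arene-to-dione reduction that turns resorcinol into cyclohexane-1,3-dione; 2 is achiral.

Step 2
Reactants: 2 5-hydroxycyclohexane-1,3-dione
Product: 3 rac-3-ethoxy-5-hydroxycyclohex-2-en-1-one
Conditions: EtOH, TsOH·H2O (2 mol %), 3 Å molecular sieves, 25 °C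
Reagents that add atoms: ethanol CCO
Why: Acid-catalysed enol etherification of a cyclic 1,3-dione (vinylogous Fischer esterification); both carbonyls of the symmetric dione give the same racemic product, and room temperature keeps the β-hydroxyl from dehydrating towards a phenol.

Step 3
Reactants: 3 rac-3-ethoxy-5-hydroxycyclohex-2-en-1-one
Product: 5 rac-5-hydroxy-3-methylcyclohex-2-en-1-one, via tertiary carbinol 4 (not isolated)
Conditions: MeLi (2.3 equiv), THF, −78 to 0 °C; then 1 M HCl, 0 °C
Reagents that add atoms: methyllithium [Li]C
Why: Stork–Danheiser transposition: after the first equivalent has deprotonated the hydroxyl, MeLi adds 1,2 to the vinylogous ester, and brief cold acid hydrolysis of the enol ether carbinol expels ethanol and leaves the methyl on the β-carbon of the new enone.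

Step 4
Reactants: 5 rac-5-hydroxy-3-methylcyclohex-2-en-1-one
Product: 6 (R)-5-hydroxy-3-methylcyclohex-2-en-1-one
Conditions: Candida antarctica lipase B (immobilised), vinyl acetate (3 equiv), t-BuOMe, 25 °C, stopped just beyond half conversion; chromatography
Reagents that add atoms: none
Why: Lipase-catalysed kinetic resolution by irreversible transesterification; by the size rule for secondary alcohols (methyl-bearing sp2 flank as the large group) the (S)-alcohol should be acetylated faster, so the (R)-alcohol is recovered and fixes C8 of the target.

Step 5
Reactants: 6 (R)-5-hydroxy-3-methylcyclohex-2-en-1-one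
Product: 7 (R)-3-methyl-5-(trimethylsilyloxy)cyclohex-2-en-1-one
Conditions: Me3SiCl, Et3N, CH2Cl2, 0 °C
Reagents that add atoms: chlorotrimethylsilane C[Si](C)(C)Cl
Why: Standard silylation of a secondary alcohol; the TMS group is a short-lived mask that only has to block the six-centre retro-aldol of a free β-hydroxy ketone during the hot stage of step 9 and then falls off in the work-up of step 10.

Step 6
Reactants: 8 methyl propiolate; 9 tert-butyldimethyl(vinyloxy)silane
Product: 11 rac-methyl 4-hydroxycyclobut-1-ene-1-carboxylate, via silyl ether 10 (not isolated)
Conditions: HN(SO2CF3)2 (2 mol %), CH2Cl2, −78 °C; then aq HF (48 %), MeCN, 0 °C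
Reagents that add atoms: none
Why: Acid-catalysed stepwise (2+2) cycloaddition of a silyl enol ether with a propiolate (Mukaiyama–Michael addition of the enol ether CH2 to the alkyne terminus, then closure of the allenoate onto the silyloxycarbenium carbon) gives the 4-silyloxycyclobut-1-ene-1-carboxylate regiochemistry directly, and HF in the same flask frees the alcohol needed for resolution. Everything is kept at or below 0 °C because 3-oxy-substituted cyclobutenes open conrotatorily near room temperature.

Step 7
Reactants: 11 rac-methyl 4-hydroxycyclobut-1-ene-1-carboxylate
Product: 12 methyl (S)-4-hydroxycyclobut-1-ene-1-carboxylate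
Conditions: Candida antarctica lipase B (immobilised), vinyl acetate (3 equiv), t-BuOMe, 4 °C, stopped just beyond half conversion; chromatography at 0 °C
Reagents that add atoms: none
Why: Lipase-catalysed kinetic resolution of a cyclic allylic alcohol; the ester-bearing sp2 carbon is clearly the large group, so the (R)-alcohol should be acetylated and the (S)-alcohol, which fixes C3 of the target, recovered.

Step 8
Reactants: 12 methyl (S)-4-hydroxycyclobut-1-ene-1-carboxylate
Product: 13 methyl (S)-4-(tert-butyldimethylsilyloxy)cyclobut-1-ene-1-carboxylate
Conditions: t-BuMe2SiCl, imidazole, CH2Cl2, 0 °C; stored at −20 °C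
Reagents that add atoms: tert-butyldimethylsilyl chloride CC(C)(C)[Si](C)(C)Cl
Why: Imidazole-mediated silylation under conditions too weakly basic to form the alkoxide, which would trigger ring opening; the TBS ether must last to the final step.

Step 9
Reactants: 7 (R)-3-methyl-5-(trimethylsilyloxy)cyclohex-2-en-1-one; 13 methyl (S)-4-(tert-butyldimethylsilyloxy)cyclobut-1-ene-1-carboxylate (1.3 equiv)
Product: 15 methyl (3S,8R)-3-(tert-butyldimethylsilyloxy)-10-methyl-6-oxo-8-(trimethylsilyloxy)cyclodeca-1(10),4-diene-4-carboxylate (C1=C10 E; C4=C5 ring-cis), via tricyclic photoadduct 14 (not isolated)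
Conditions: hν (350 nm, Pyrex), CH2Cl2, −40 °C; solvent removed cold; then PhMe (0.01 M), 190 °C, sealed silylated tube, short heating; then 1,4-diazabicyclo[2.2.2]octane (10 mol %), 25 °C
Reagents that add atoms: none
Why: Excitation of 7 gives its triplet, which adds stepwise to the acrylate-type alkene of 13 through a 1,4-biradical; the closest known reaction type is the enone–cyclobutene (2+2) photocycloaddition followed by thermal opening of the resulting bicyclo[2.2.0]hexane to a cyclodeca-1,5-diene. Head-to-head orientation (C4 to C5, C1 to C10) is the normal outcome for an electron-poor alkene and is needed to place the ester on C4, and the cis-anti-cis tricycle should dominate because the cyclobutene approaches exo and the six–four fusion closes cis. Two four-membered rings are closed by radical recombination and no medium ring is cyclised: the ten-membered ring appears when heating breaks first the central C1–C4 bond and then C5–C10 of the 1,4-diyl, the ester stabilising the C4 radical. The four cyclobutane stereocentres (C1, C4, C5, C10) are all erased, so the facial mixture of adducts converges and only C3 (from 13) and C8 (from 7) remain. The step needs E geometry at C1=C10, which follows when the diyl cleaves with C9 kept anti to C2 and the conformational change is taken up at the planar, ester-bearing C4, and it needs ring-cis geometry at C4=C5, the fumarate-like placement of ketone and ester, which reversible amine addition to the doubly activated alkene secures. The TMS ether blocks retro-aldol cleavage at 190 °C, and heating must stay short and below the Cope threshold of the E,Z-diene.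

Step 10
Reactants: 15 the keto ester from step 9
Product: 17 (3S,8R)-3-(tert-butyldimethylsilyloxy)-4-(hydroxymethyl)-10-methylcyclodeca-1(10)E,4Z-diene-6,8-diol (both C6 epimers), via silylated diol 16 (not isolated)
Conditions: i-Bu2AlH (5 equiv), CH2Cl2, −78 °C; potassium sodium tartrate (aq); then K2CO3 (cat.), MeOH, 0 °C
Reagents that add atoms: none
Why: i-Bu2AlH reduces the ketone and the conjugated ester in the 1,2 sense (the C6 configuration is irrelevant because C6 is re-oxidised in step 12), and mild methanolysis removes only the TMS ether; C15 thus reaches its final oxidation level before any lactone exists.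

Step 11
Reactants: 17 the triol from step 10
Product: 18 the C15 tert-butyldiphenylsilyl ether of 17 (C6–OH and C8–OH free)
Conditions: t-BuPh2SiCl (1.05 equiv), imidazole, CH2Cl2, −20 to 0 °C
Reagents that add atoms: tert-butyldiphenylsilyl chloride CC(C)(C)[Si](Cl)(c1ccccc1)c1ccccc1
Why: A bulky silyl chloride selects the primary allylic hydroxyl over the two secondary ones; TBDPS is chosen because it must survive the acid removal of a TES ether in step 16.

Step 12
Reactants: 18 the diol from step 11
Product: 19 (3S,8R)-3-(tert-butyldimethylsilyloxy)-4-(tert-butyldiphenylsilyloxymethyl)-8-hydroxy-10-methylcyclodeca-1(10)E,4Z-dien-6-one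
Conditions: MnO2 (20 equiv), CH2Cl2, 25 °C
Reagents that add atoms: none
Why: MnO2 oxidises only allylic alcohols, so both C6 epimers converge on the enone while the saturated C8 carbinol is untouched; the ketone needed at C7 is restored with C8–OH free.

Step 13
Reactants: 19 the β-hydroxy enone from step 12
Product: 21 methyl 2-[7-yl]acetate of the ring of 19, with the acetate arm on C7 cis to the C8 oxygen (H-7α) and C8–O as its triethylsilyl ether, via lithium alkoxide 20 (not isolated)
Conditions: LiN(i-Pr)2 (2.3 equiv), THF/DMPU, −78 to −50 °C; BrCH2CO2Me, −78 °C; then Et3SiOSO2CF3 (1.5 equiv), −78 °C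
Reagents that add atoms: methyl bromoacetate COC(=O)CBr; triethylsilyl trifluoromethanesulfonate CC[Si](CC)(CC)OS(=O)(=O)C(F)(F)F
Why: Fráter–Seebach-type alkylation of a β-hydroxy carbonyl dianion: lithium bridges the C8 alkoxide and the enolate oxygen, C7 is the only sp3 α-carbon, and the electrophile enters on the outer face anti to C9, which places the arm cis to the C8 oxygen. An alkoxide cannot be eliminated as a silyloxide could, and its silylation in the flask prevents lactonisation onto the cis ester.

Step 14
Reactants: 21 the keto ester from step 13
Product: 23 the trans-fused 6α,12-olide (H-6β, H-7α) with 3β-OTBS, 8β-OTES, 15-OTBDPS and the E-alkene C1=C10, via hydroxy ester 22 (not isolated)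
Conditions: (R)-B-methyl CBS oxazaborolidine [(R)-1-methyl-3,3-diphenyltetrahydro-1H,3H-pyrrolo[1,2-c][1,3,2]oxazaborole] (0.5 equiv), catecholborane (2 equiv), PhMe, −78 °C; MeOH; then pyridinium p-toluenesulfonate (cat.), PhMe, 50 °C
Reagents that add atoms: none
Why: Corey–Bakshi–Shibata reduction: catalyst-controlled 1,2-hydride delivery to the enone carbonyl, with the C4=C5 alkenyl flank as the large group, should give the 6α-alcohol trans to the C7 arm; acid-catalysed lactonisation of this γ-hydroxy ester then closes the trans-fused γ-lactone with loss of methanol.

Step 15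
Reactants: 23 the lactone from step 14
Product: 26 the α-methylene lactone (C11=C13) of 23, via Mannich base 24 (not isolated), via ammonium iodide 25 (not isolated)
Conditions: LiN(SiMe3)2, THF, −78 °C; CH2=NMe2+ I−, −78 to 0 °C; then MeI, THF/MeOH, 25 °C; then NaHCO3 (aq), EtOAc, 25 °C
Reagents that add atoms: N,N-dimethylmethyleneiminium iodide (Eschenmoser's salt) C=[N+](C)C.[I-]
Why: Mannich reaction of the lactone enolate with Eschenmoser's salt, N-methylation and base-induced loss of trimethylamine is the standard α-methylenation of γ-lactones; at this stage the lactone α-CH2 is the only acidic C–H and no base-labile ester is present.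

Step 16
Reactants: 26 the α-methylene lactone from step 15
Product: 27 the 8β-alcohol (3β-OTBS and 15-OTBDPS retained)
Conditions: pyridinium p-toluenesulfonate (cat.), MeOH/CH2Cl2, 0 °C
Reagents that add atoms: none
Why: Acid methanolysis removes a secondary TES ether much faster than a secondary TBS or a primary TBDPS ether, so C8–OH alone is exposed.

Step 17
Reactants: 27 the 8β-alcohol from step 16; 28 (S)-2-methylbutanoic acid
Product: 29 the 8β-[(S)-2-methylbutanoate] of 27
Conditions: N,N'-dicyclohexylcarbodiimide, 4-(dimethylamino)pyridine (0.2 equiv), CH2Cl2, 0 to 25 °C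
Reagents that add atoms: none
Why: Steglich esterification of the only free hydroxyl; the stereocentre of the acid is carried in unchanged, with catalytic base at low temperature limiting ketene-type epimerisation.

Step 18
Reactants: 29 the ester from step 17
Product: 30 the 1β,10α-epoxide (1R,10R) of 29
Conditions: 3-ClC6H4CO3H (1.1 equiv), NaHCO3, CH2Cl2, 0 °C
Reagents that add atoms: 3-chloroperoxybenzoic acid OOC(=O)c1cccc(Cl)c1
Why: Peracid (Prilezhaev) epoxidation is selective for the only electron-rich alkene (C4=C5 carries three allylic oxygens, C11=C13 is an acrylate) and is stereospecific, so the E-alkene gives the trans epoxide. Attack on the outward face of the E-alkene, in the conformer with C14 on the β-face, should give the 1β,10α isomer.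

Step 19
Reactants: 30 the epoxide from step 18
Product: 31 CNP0267576.2 (target)
Conditions: Bu4NF/AcOH (1:1, excess), THF, 0 to 25 °C
Reagents that add atoms: none
Why: Fluoride cleaves both silyl ethers; the acetic acid buffer protects the epoxide from transannular opening, the α-methylene lactone from conjugate addition and the ester from migration.

## Compound list

1 | phloroglucinol (benzene-1,3,5-triol) | Oc1cc(O)cc(O)c1 | starting material
2 | 5-hydroxycyclohexane-1,3-dione | O=C1CC(O)CC(=O)C1 | intermediate
3 | rac-3-ethoxy-5-hydroxycyclohex-2-en-1-one | CCOC1=CC(=O)CC(O)C1 | intermediate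
4 | rac-3-ethoxy-1-methylcyclohex-2-ene-1,5-diol (dilithium salt in the flask; not isolated) | CCOC1=CC(C)(O)CC(O)C1 | intermediate
5 | rac-5-hydroxy-3-methylcyclohex-2-en-1-one | CC1=CC(=O)CC(O)C1 | intermediate
6 | (R)-5-hydroxy-3-methylcyclohex-2-en-1-one | CC1=CC(=O)C[C@H](O)C1 | intermediate
7 | (R)-3-methyl-5-(trimethylsilyloxy)cyclohex-2-en-1-one | CC1=CC(=O)C[C@H](O[Si](C)(C)C)C1 | intermediate
8 | methyl propiolate | C#CC(=O)OC | starting material
9 | tert-butyldimethyl(vinyloxy)silane | C=CO[Si](C)(C)C(C)(C)C | starting material
10 | rac-methyl 4-(tert-butyldimethylsilyloxy)cyclobut-1-ene-1-carboxylate (not isolated) | COC(=O)C1=CCC1O[Si](C)(C)C(C)(C)C | intermediate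
11 | rac-methyl 4-hydroxycyclobut-1-ene-1-carboxylate | COC(=O)C1=CCC1O | intermediate
12 | methyl (S)-4-hydroxycyclobut-1-ene-1-carboxylate | COC(=O)C1=CC[C@@H]1O | intermediate
13 | methyl (S)-4-(tert-butyldimethylsilyloxy)cyclobut-1-ene-1-carboxylate | COC(=O)C1=CC[C@@H]1O[Si](C)(C)C(C)(C)C | intermediate
14 | cis-anti-cis photoadduct (not isolated): cyclohexanone C5–C10 fused at C5–C10 to a bicyclo[2.2.0]hexane (C5, C10, C1, C4 and C1–C4); CO2Me on C4, CH3 on C10, OTBS on C3 (S), OTMS on C8 (R); facial diastereomers at C1, C4, C5, C10 | COC(=O)C12[C@@H](O[Si](C)(C)C(C)(C)C)CC1C1(C)C[C@@H](O[Si](C)(C)C)CC(=O)C12 | intermediate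
15 | methyl (3S,8R)-3-(tert-butyldimethylsilyloxy)-10-methyl-6-oxo-8-(trimethylsilyloxy)cyclodeca-1(10),4-diene-4-carboxylate; C1=C10 E, C4=C5 ring-cis (C3 and C6 on the same side) | O=C1/C=C(/C(=O)OC)[C@@H](O[Si](C)(C)C(C)(C)C)C/C=C(\C)C[C@@H](O[Si](C)(C)C)C1 | intermediate
16 | (3S,8R)-3-(tert-butyldimethylsilyloxy)-4-(hydroxymethyl)-10-methyl-8-(trimethylsilyloxy)cyclodeca-1(10)E,4Z-dien-6-ol, both C6 epimers (not isolated) | OC1/C=C(/CO)[C@@H](O[Si](C)(C)C(C)(C)C)C/C=C(\C)C[C@@H](O[Si](C)(C)C)C1 | intermediate
17 | (3S,8R)-3-(tert-butyldimethylsilyloxy)-4-(hydroxymethyl)-10-methylcyclodeca-1(10)E,4Z-diene-6,8-diol, both C6 epimers | OC1/C=C(/CO)[C@@H](O[Si](C)(C)C(C)(C)C)C/C=C(\C)C[C@@H](O)C1 | intermediate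
18 | (3S,8R)-3-(tert-butyldimethylsilyloxy)-4-(tert-butyldiphenylsilyloxymethyl)-10-methylcyclodeca-1(10)E,4Z-diene-6,8-diol, both C6 epimers | OC1/C=C(/CO[Si](c2ccccc2)(c2ccccc2)C(C)(C)C)[C@@H](O[Si](C)(C)C(C)(C)C)C/C=C(\C)C[C@@H](O)C1 | intermediate
19 | (3S,8R)-3-(tert-butyldimethylsilyloxy)-4-(tert-butyldiphenylsilyloxymethyl)-8-hydroxy-10-methylcyclodeca-1(10)E,4Z-dien-6-one | O=C1/C=C(/CO[Si](c2ccccc2)(c2ccccc2)C(C)(C)C)[C@@H](O[Si](C)(C)C(C)(C)C)C/C=C(\C)C[C@@H](O)C1 | intermediate
20 | C7-alkylated β-hydroxy ketone: 19 with CH2CO2Me on C7 cis to the C8 oxygen (H-7α); lithium alkoxide in the flask (not isolated) | O=C1/C=C(/CO[Si](c2ccccc2)(c2ccccc2)C(C)(C)C)[C@@H](O[Si](C)(C)C(C)(C)C)C/C=C(\C)C[C@@H](O)[C@H]1CC(=O)OC | intermediate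
21 | 8-O-triethylsilyl ether of 20 (3β-OTBS, 7α-H, 8β-OTES, 15-OTBDPS, C6 ketone) | O=C1/C=C(/CO[Si](c2ccccc2)(c2ccccc2)C(C)(C)C)[C@@H](O[Si](C)(C)C(C)(C)C)C/C=C(\C)C[C@@H](O[Si](CC)(CC)CC)[C@H]1CC(=O)OC | intermediate
22 | 6α-hydroxy ester from 21 (H-6β; not isolated) | O[C@@H]1/C=C(/CO[Si](c2ccccc2)(c2ccccc2)C(C)(C)C)[C@@H](O[Si](C)(C)C(C)(C)C)C/C=C(\C)C[C@@H](O[Si](CC)(CC)CC)[C@H]1CC(=O)OC | intermediate
23 | trans-fused 6α,12-olide with saturated C11: 3β-OTBS, 8β-OTES, 15-OTBDPS, C1=C10 E, C4=C5 Z | O=C1O[C@@H]2/C=C(/CO[Si](c3ccccc3)(c3ccccc3)C(C)(C)C)[C@@H](O[Si](C)(C)C(C)(C)C)C/C=C(\C)C[C@@H](O[Si](CC)(CC)CC)[C@H]2C1 | intermediate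
24 | 11-(dimethylaminomethyl) lactone, C11 epimers (not isolated) | CN(C)CC1C(=O)O[C@@H]2/C=C(/CO[Si](c3ccccc3)(c3ccccc3)C(C)(C)C)[C@@H](O[Si](C)(C)C(C)(C)C)C/C=C(\C)C[C@@H](O[Si](CC)(CC)CC)[C@@H]12 | intermediate
25 | 11-(trimethylammoniomethyl) lactone iodide (not isolated) | C[N+](C)(C)CC1C(=O)O[C@@H]2/C=C(/CO[Si](c3ccccc3)(c3ccccc3)C(C)(C)C)[C@@H](O[Si](C)(C)C(C)(C)C)C/C=C(\C)C[C@@H](O[Si](CC)(CC)CC)[C@@H]12.[I-] | intermediate
26 | α-methylene-6α,12-olide: 3β-OTBS, 8β-OTES, 15-OTBDPS | C=C1C(=O)O[C@@H]2/C=C(/CO[Si](c3ccccc3)(c3ccccc3)C(C)(C)C)[C@@H](O[Si](C)(C)C(C)(C)C)C/C=C(\C)C[C@@H](O[Si](CC)(CC)CC)[C@@H]12 | intermediate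
27 | α-methylene-6α,12-olide: 3β-OTBS, 8β-OH, 15-OTBDPS | C=C1C(=O)O[C@@H]2/C=C(/CO[Si](c3ccccc3)(c3ccccc3)C(C)(C)C)[C@@H](O[Si](C)(C)C(C)(C)C)C/C=C(\C)C[C@@H](O)[C@@H]12 | intermediate
28 | (S)-2-methylbutanoic acid | CC[C@H](C)C(=O)O | starting material
29 | 8β-[(S)-2-methylbutanoyloxy] α-methylene-6α,12-olide: 3β-OTBS, 15-OTBDPS, C1=C10 E | C=C1C(=O)O[C@@H]2/C=C(/CO[Si](c3ccccc3)(c3ccccc3)C(C)(C)C)[C@@H](O[Si](C)(C)C(C)(C)C)C/C=C(\C)C[C@@H](OC(=O)[C@@H](C)CC)[C@@H]12 | intermediate
30 | 1β,10α-epoxide of 29 (1R,10R) | C=C1C(=O)O[C@@H]2/C=C(/CO[Si](c3ccccc3)(c3ccccc3)C(C)(C)C)[C@@H](O[Si](C)(C)C(C)(C)C)C[C@H]3O[C@]3(C)C[C@@H](OC(=O)[C@@H](C)CC)[C@@H]12 | intermediate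
31 | CNP0267576.2: 1β,10α-epoxy-3β,15-dihydroxy-8β-[(S)-2-methylbutanoyloxy]germacra-4Z,11(13)-dien-6α,12-olide | C=C1C(=O)O[C@@H]2/C=C(/CO)[C@@H](O)C[C@H]3O[C@]3(C)C[C@@H](OC(=O)[C@@H](C)CC)[C@@H]12 | target

## Step count and least certain steps

Total step count: 19. Longest linear sequence: 16 steps (steps 1–5 and 9–19); the cyclobutene branch (steps 6–8) joins at step 9.

Step 9 (key step). Three things can go wrong.
- In the photochemical stage the cyclobutene may ring-open, or add in the head-to-tail sense, before the triplet enone captures it.
- In the thermal stage the 1,4-diyl can cleave from the other chair and give Z geometry at C1=C10.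
- The doubly activated dienone, once formed, can be consumed at 190 °C by Cope rearrangement to the divinylcyclohexane, by loss of silanol next to the ketone, or by addition reactions.

The fallback fragments the tricycle at the alcohol oxidation level. Setting out from 14, NaBH4 in MeOH at 0 °C would reduce the ketone to the tricyclic hydroxy ester F1. Heating F1 in toluene as in step 9 would give the cyclodecadienol ester F2, which has no β-silyloxy ketone and only a singly activated alkene. The conditions of step 10 would then carry F2 through 16 to 17, where the route is rejoined without extra steps. The C1=C10 geometry would have to be checked at F2, because this fallback removes the decomposition channels but not the choice between the two chairs.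

Step 13. The second deprotonation has to occur at C7 next to an alkoxide. Deprotonation at the γ-positions (C3, C15), retro-aldol opening of the lithium aldolate, or delivery of the electrophile to the wrong face of a non-chelated enolate would erode yield or the C7 configuration. The fallback gives up chelation and sets C7 by kinetic protonation. Setting out from 19, Et3SiOSO2CF3 and 2,6-lutidine would give the silyl ether F3. Its mono-enolate (LiN(i-Pr)2, −78 °C) would be alkylated with methyl bromoacetate anti to the silyloxy group, which is expected to give the C7 epimer F4. Re-enolisation of F4 with LiN(SiMe3)2 and a quench with a hindered phenol at −78 °C would put the proton on the face the electrophile had used and so invert C7, arriving at 21.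

Step 14. The catalyst must tell the alkenyl flank from an α-branched alkyl flank. If that distinction is weak, or opposed by the conformation of the ring, facial selectivity at C6 will be poor. The fallback corrects C6 by inversion and does not rely on facial control. Setting out from 21, NaBH4/CeCl3·7H2O would give the 6β-hydroxy ester F5, which lactonises to the cis-fused lactone F6. LiOH would open F6 to the hydroxy acid F7, kept as its lithium salt and acidified only at the moment of use. An intramolecular Mitsunobu reaction (PPh3, diisopropyl azodicarboxylate) would then close the lactone with inversion at allylic C6 and return to 23.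

Step 6. With an aldehyde-derived silyl enol ether the zwitterion may collapse to the open-chain Michael product, or the vinyl ether may oligomerise, before the four-membered ring closes. The fallback builds the saturated ring first. Setting out from 9, the same acid-catalysed (2+2) cycloaddition with methyl acrylate (EtAlCl2 as catalyst) would give the trans cyclobutane ester F8. Its enolate would be selenenylated with PhSeBr to the selenide F9, and H2O2 would oxidise F9 to the selenoxide F10. F10 eliminates syn and away from the oxygen-bearing carbon, arriving at 10, which the HF treatment of step 6 converts into 11.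

Step 18. The face of C1=C10 that the peracid reaches depends on which rotamer of the E-alkene the ring prefers, so facial selectivity may be poor if the conformer with C14 on the α-face is populated. The fallback replaces substrate control by reagent control: a Shi epoxidation of 29 with Oxone (2KHSO5·KHSO4·K2SO4) and the D-fructose-derived ketone 1,2:4,5-di-O-isopropylidene-β-D-erythro-2,3-hexodiulo-2,6-pyranose, whose spiro transition state selects one face of E-trisubstituted alkenes. It sets out from 29 and returns at 30 and makes no new compound (F0).

## Further compounds

F1 | step 9 | tricyclic hydroxy ester (14 with C6–OH in place of the ketone; C6 epimers) | COC(=O)C12[C@@H](O[Si](C)(C)C(C)(C)C)CC1C1(C)C[C@@H](O[Si](C)(C)C)CC(O)C12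
F2 | step 9 | methyl (3S,8R)-3-(tert-butyldimethylsilyloxy)-6-hydroxy-10-methyl-8-(trimethylsilyloxy)cyclodeca-1(10),4-diene-4-carboxylate (C1=C10 E, C4=C5 ring-cis; C6 epimers) | OC1/C=C(/C(=O)OC)[C@@H](O[Si](C)(C)C(C)(C)C)C/C=C(\C)C[C@@H](O[Si](C)(C)C)C1
F3 | step 13 | 8-O-triethylsilyl ether of 19 | O=C1/C=C(/CO[Si](c2ccccc2)(c2ccccc2)C(C)(C)C)[C@@H](O[Si](C)(C)C(C)(C)C)C/C=C(\C)C[C@@H](O[Si](CC)(CC)CC)C1
F4 | step 13 | C7 epimer of 21 (acetate arm trans to the C8 oxygen) | O=C1/C=C(/CO[Si](c2ccccc2)(c2ccccc2)C(C)(C)C)[C@@H](O[Si](C)(C)C(C)(C)C)C/C=C(\C)C[C@@H](O[Si](CC)(CC)CC)[C@@H]1CC(=O)OC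
F5 | step 14 | 6β-hydroxy ester (C6 epimer of 22) | O[C@H]1/C=C(/CO[Si](c2ccccc2)(c2ccccc2)C(C)(C)C)[C@@H](O[Si](C)(C)C(C)(C)C)C/C=C(\C)C[C@@H](O[Si](CC)(CC)CC)[C@H]1CC(=O)OC
F6 | step 14 | cis-fused 6β,12-olide (C6 epimer of 23) | O=C1O[C@H]2/C=C(/CO[Si](c3ccccc3)(c3ccccc3)C(C)(C)C)[C@@H](O[Si](C)(C)C(C)(C)C)C/C=C(\C)C[C@@H](O[Si](CC)(CC)CC)[C@H]2C1
F7 | step 14 | 6β-hydroxy acid from F6 | O[C@H]1/C=C(/CO[Si](c2ccccc2)(c2ccccc2)C(C)(C)C)[C@@H](O[Si](C)(C)C(C)(C)C)C/C=C(\C)C[C@@H](O[Si](CC)(CC)CC)[C@H]1CC(=O)O
F8 | step 6 | rac-methyl trans-2-(tert-butyldimethylsilyloxy)cyclobutane-1-carboxylate | COC(=O)C1CCC1O[Si](C)(C)C(C)(C)C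
F9 | step 6 | rac-methyl 2-(tert-butyldimethylsilyloxy)-1-(phenylselanyl)cyclobutane-1-carboxylate | COC(=O)C1([Se]c2ccccc2)CCC1O[Si](C)(C)C(C)(C)C
F10 | step 6 | selenoxide of F9 | COC(=O)C1([Se](=O)c2ccccc2)CCC1O[Si](C)(C)C(C)(C)C
F0 | step 18 | none | none
A1 | alternative 1 | isoxazoline-bridged ten-membered lactone | O=C1O[C@@H]2/C=C(/CO[Si](C)(C)C(C)(C)C)[C@@H]3CC(=NO3)[C@](C)(O[Si](CC)(CC)CC)C[C@@H](OCc4ccc(OC)cc4)[C@H]2C1
A2 | alternative 1 | open-chain aldoxime with diene terminus and preformed lactone | ON=C[C@](C)(O[Si](CC)(CC)CC)C[C@@H](OCc1ccc(OC)cc1)[C@H]1CC(=O)O[C@@H]1/C=C(/CO[Si](C)(C)C(C)(C)C)C=C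
A3 | alternative 2 | bis-silyl ether of the target | C=C1C(=O)O[C@@H]2/C=C(/CO[Si](C)(C)C(C)(C)C)[C@@H](O[Si](C)(C)C(C)(C)C)C[C@H]3O[C@]3(C)C[C@@H](OC(=O)[C@@H](C)CC)[C@@H]12
A4 | alternative 2 | ring acid with C6 methylene and an acrylic acid on C7 | C=C(C(=O)O)[C@H]1C/C=C(/CO[Si](C)(C)C(C)(C)C)[C@@H](O[Si](C)(C)C(C)(C)C)C[C@H]2O[C@]2(C)C[C@H]1OC(=O)[C@@H](C)CC
A5 | alternative 3 | 1(10)-ene precursor of the target with free C3–OH and C15 silyl ether | C=C1C(=O)O[C@@H]2/C=C(/CO[Si](C)(C)C(C)(C)C)[C@@H](O)C/C=C(\C)C[C@@H](OC(=O)[C@@H](C)CC)[C@@H]12
A6 | alternative 3 | open-chain (Z)-alkenyl iodide aldehyde carrying the lactone and the C8 ester | C=C1C(=O)O[C@H](/C=C(\I)CO[Si](C)(C)C(C)(C)C)[C@H]1[C@H](OC(=O)[C@@H](C)CC)C/C(C)=C/CC=O
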